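## Retrosynthetic overview

1. The target, GA32, is gibberellic acid (GA3) plus two hydroxyls (12α and 15β). GA3 supplies the other eight stereocentres, rings A–C and the lactone, none of which is broken.
2. Both new carbinol configurations (12α, 15β) are set last, in one substrate-controlled hydride reduction of a 12,15-diketone.
3. C15–O: selenium dioxide oxidation of the 16-ene, an ene reaction followed by the [2,3]-sigmatropic shift of the allylseleninic acid (key bond formation).
4. C12–O: C12 is unactivated in GA3, so ring D is opened at C13–C16 (ozonolysis/borohydride, then periodate). The C13 ketone then allows enolate hydroxylation at C12.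
5. Ring order: A, B, C and the lactone are kept from GA3. Ring D is re-formed by ketyl–alkyne 5-exo-dig cyclisation (C13–C16), which restores 13-OH and the 16-methylene; C17 is put back by Ohira–Bestmann homologation.

Assumption: gibberellic acid (GA3), the bulk fermentation product sold as a plant growth regulator, is taken as the commercial chiral starting material; gibberellin numbering is used throughout.

The route has not been run; the stereochemical outcomes at C12 and C15 are predictions from a hand-built model of the ring system.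

## Route

Step 1
Reactants: 1 gibberellic acid (GA3)
Product: 2 GA3 2-(trimethylsilyl)ethyl ester
Conditions: Me3SiCH2CH2OH (3 equiv), DCC, DMAP (cat.), CH2Cl2, 0 °C to rt
Reagents that add atoms: 2-(trimethylsilyl)ethanol, C[Si](C)(C)CCO
Why: Steglich esterification of the only carboxylic acid; the hindered 3-OH and the tertiary 13-OH cannot compete with the excess primary alcohol, and no stereocentre is touched.

Step 2
Reactants: 2 GA3 2-(trimethylsilyl)ethyl ester
Product: 3 3-O-TBS GA3 2-(trimethylsilyl)ethyl ester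
Conditions: TBSCl, imidazole, DMAP (cat.), DMF, 40 °C
Reagents that add atoms: tert-butyldimethylsilyl chloride, CC(C)(C)[Si](C)(C)Cl
Why: Silyl ether formation at the secondary allylic 3-OH; the bridgehead tertiary 13-OH does not react with TBSCl/imidazole.

Step 3
Reactants: 3 3-O-TBS GA3 2-(trimethylsilyl)ethyl ester
Product: 5 17-nor-13,16-diol (both C16 epimers), via 17-nor-16-ketone 4 (not isolated)
Conditions: O3 (1.0 equiv), CH2Cl2/MeOH, pyridine, −78 °C; then NaBH4, −78 °C to 0 °C
Reagents that add atoms: ozone, [O-][O+]=O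
Why: Criegee ozonolysis with reductive work-up: the electron-rich 1,1-disubstituted 16-ene reacts far faster than the ring A alkene (flanked by two allylic C–O bonds and the silyl ether), and borohydride reduces the 16-ketone; the C16 configuration is irrelevant because C16 becomes an aldehyde next.

Step 4
Reactants: 5 17-nor-13,16-diol
Product: 6 13,16-seco-17-nor keto-aldehyde (ring C 13-ketone; C8 carries CH2–CHO)
Conditions: NaIO4, THF/H2O (pH 7 buffer), 0 °C to rt
Reagents that add atoms: none
Why: Malaprade glycol cleavage: the gauche tertiary/secondary diol forms the cyclic periodate and the C13–C16 bond breaks, opening ring D and making C13 a ketone that activates C12.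

Step 5
Reactants: 6 13,16-seco-17-nor keto-aldehyde
Product: 7 13,16-seco 13-ketone with C8-propargyl group (C15–C16≡C17)
Conditions: dimethyl (1-diazo-2-oxopropyl)phosphonate, K2CO3, MeOH, 0 °C to rt
Reagents that add atoms: Ohira–Bestmann reagent, CC(=O)C(=[N+]=[N-])P(=O)(OC)OC
Why: Ohira–Bestmann (Seyferth–Gilbert) homologation turns the aldehyde into the terminal alkyne and restores C17; irreversible alkyne formation outruns the reversible intramolecular aldol, and the ketone is inert to the reagent under carbonate conditions.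

Step 6
Reactants: 7 13,16-seco 13-ketone with C8-propargyl group
Product: 9 12-hydroxy-13-ketone (both C12 epimers), via potassium enolate 8 (not isolated)
Conditions: KN(SiMe3)2 (1.1 equiv), THF, −78 °C; (±)-2-(phenylsulfonyl)-3-phenyloxaziridine; then AcOH
Reagents that add atoms: Davis oxaziridine (racemic), O=S(=O)(N1OC1c1ccccc1)c1ccccc1
Why: Davis hydroxylation of the kinetic enolate: deprotonation goes to C12 because C14 is neopentylic (next to quaternary C8); the C12 configuration is left uncontrolled because C12 is taken to the ketone in step 9.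

Step 7
Reactants: 9 12-hydroxy-13-ketone
Product: 10 3-O-TBS 12ξ-hydroxy-GA3 2-(trimethylsilyl)ethyl ester (ring D re-formed; C12 epimers)
Conditions: SmI2 (3 equiv), HMPA, t-BuOH, THF, −78 °C to 0 °C
Reagents that add atoms: none
Why: Ketyl–alkyne radical cyclisation (Stork/Molander type, 5-exo-dig): the samarium ketyl at C13 adds to the internal alkyne carbon and the vinyl radical is reduced and protonated to the 16-methylene; the tether from C8 allows bond formation on one face only, so C13 is set by C8, and the free 12-OH, present as a samarium alkoxide, is the poorest leaving group available and is expected to be kept.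

Step 8
Reactants: 10 3-O-TBS 12ξ-hydroxy-GA3 2-(trimethylsilyl)ethyl ester
Product: 13 3-O-TBS 12ξ,15α-dihydroxy-GA3 2-(trimethylsilyl)ethyl ester, via allylseleninic acid 11 (not isolated), via selenium ester 12 (not isolated)
Conditions: SeO2 (0.5 equiv), t-BuOOH (3 equiv), CH2Cl2, 0 °C to rt
Reagents that add atoms: selenium dioxide, O=[Se]=O (delivers the C15 oxygen; re-formed by tert-butyl hydroperoxide, CC(C)(C)OO)
Why: Selenium dioxide allylic oxidation (Sharpless–Umbreit): ene reaction at C17 gives the allylseleninic acid, whose [2,3]-sigmatropic rearrangement forms the C15–O bond and returns the exocyclic alkene; C15 is the only allylic carbon with hydrogen, and oxygen is expected on the exo (α) face, which does not matter because C15 is oxidised next.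

Step 9
Reactants: 13 3-O-TBS 12ξ,15α-dihydroxy-GA3 2-(trimethylsilyl)ethyl ester
Product: 14 3-O-TBS 12,15-dioxo-GA3 2-(trimethylsilyl)ethyl ester
Conditions: Dess–Martin periodinane (3 equiv), pyridine, CH2Cl2, 0 °C to rt
Reagents that add atoms: none
Why: Dess–Martin oxidation of the two secondary carbinols (C12 and allylic C15) erases both unwanted configurations; the tertiary 13-OH and the silyl ether are untouched, and the rearrangement-prone ketol is used at once.

Step 10
Reactants: 14 3-O-TBS 12,15-dioxo-GA3 2-(trimethylsilyl)ethyl ester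
Product: 15 3-O-TBS GA32 2-(trimethylsilyl)ethyl ester
Conditions: NaBH4, CeCl3·7H2O, MeOH/THF, −78 °C; AcOH quench
Reagents that add atoms: none
Why: Luche reduction under substrate control: at C15 hydride enters from the exo (α) face, away from the axial C11–H, giving the 15β carbinol; at C12 the α face is blocked by the axial C9–C10 bond, so hydride enters from the β face and gives the 12α carbinol, as with 11-oxo steroids.

Step 11
Reactants: 15 3-O-TBS GA32 2-(trimethylsilyl)ethyl ester
Product: 16 GA32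
Conditions: Bu4NF (4 equiv), THF, 0 °C to rt; then dilute HCl to pH 3
Reagents that add atoms: none
Why: Fluoride removes the silyl ether and fragments the 2-(trimethylsilyl)ethyl ester (β-elimination to ethene and Me3SiF) without hydroxide, which spares the base-labile allylic lactone; no stereocentre is touched.

## Compound list

1 | gibberellic acid (GA3) | C=C1C[C@]23C[C@@]1(O)CC[C@H]2[C@@]12C=C[C@H](O)[C@@](C)(C(=O)O1)[C@H]2[C@@H]3C(=O)O | starting material
2 | GA3 2-(trimethylsilyl)ethyl ester | C=C1C[C@]23C[C@@]1(O)CC[C@H]2[C@@]12C=C[C@H](O)[C@@](C)(C(=O)O1)[C@H]2[C@@H]3C(=O)OCC[Si](C)(C)C | intermediate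
3 | 3-O-TBS GA3 2-(trimethylsilyl)ethyl ester | C=C1C[C@]23C[C@@]1(O)CC[C@H]2[C@@]12C=C[C@H](O[Si](C)(C)C(C)(C)C)[C@@](C)(C(=O)O1)[C@H]2[C@@H]3C(=O)OCC[Si](C)(C)C | intermediate
4 | 17-nor-16-ketone of 3 (13-hydroxy-16-oxo; not isolated) | O=C1C[C@]23C[C@@]1(O)CC[C@H]2[C@@]12C=C[C@H](O[Si](C)(C)C(C)(C)C)[C@@](C)(C(=O)O1)[C@H]2[C@@H]3C(=O)OCC[Si](C)(C)C | intermediate
5 | 17-nor-13,16-diol of 3 (C16 epimer mixture, configuration immaterial) | OC1C[C@]23C[C@@]1(O)CC[C@H]2[C@@]12C=C[C@H](O[Si](C)(C)C(C)(C)C)[C@@](C)(C(=O)O1)[C@H]2[C@@H]3C(=O)OCC[Si](C)(C)C | intermediate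
6 | 13,16-seco-17-nor keto-aldehyde (ring C 13-ketone; C8–CH2–CHO) | O=CC[C@]23CC(=O)CC[C@H]2[C@@]12C=C[C@H](O[Si](C)(C)C(C)(C)C)[C@@](C)(C(=O)O1)[C@H]2[C@@H]3C(=O)OCC[Si](C)(C)C | intermediate
7 | 13,16-seco 13-ketone with C8-propargyl group | C#CC[C@]23CC(=O)CC[C@H]2[C@@]12C=C[C@H](O[Si](C)(C)C(C)(C)C)[C@@](C)(C(=O)O1)[C@H]2[C@@H]3C(=O)OCC[Si](C)(C)C | intermediate
8 | potassium C12(13)-enolate of 7 (not isolated) | C#CC[C@]23CC([O-])=CC[C@H]2[C@@]12C=C[C@H](O[Si](C)(C)C(C)(C)C)[C@@](C)(C(=O)O1)[C@H]2[C@@H]3C(=O)OCC[Si](C)(C)C.[K+] | intermediate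
9 | 12-hydroxy-13-ketone (C12 epimer mixture, configuration immaterial) | C#CC[C@]23CC(=O)C(O)C[C@H]2[C@@]12C=C[C@H](O[Si](C)(C)C(C)(C)C)[C@@](C)(C(=O)O1)[C@H]2[C@@H]3C(=O)OCC[Si](C)(C)C | intermediate
10 | 3-O-TBS 12ξ-hydroxy-GA3 2-(trimethylsilyl)ethyl ester (12,13-diol, C12 epimer mixture) | C=C1C[C@]23C[C@@]1(O)C(O)C[C@H]2[C@@]12C=C[C@H](O[Si](C)(C)C(C)(C)C)[C@@](C)(C(=O)O1)[C@H]2[C@@H]3C(=O)OCC[Si](C)(C)C | intermediate
11 | allylseleninic acid from 10 (15-ene, C17–Se(=O)OH; not isolated) | O[Se](=O)CC1=C[C@]23C[C@@]1(O)C(O)C[C@H]2[C@@]12C=C[C@H](O[Si](C)(C)C(C)(C)C)[C@@](C)(C(=O)O1)[C@H]2[C@@H]3C(=O)OCC[Si](C)(C)C | intermediate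
12 | 15α-O–Se–OH ester of divalent selenium, 16-methylene restored (not isolated) | C=C1[C@H](O[Se]O)[C@]23C[C@@]1(O)C(O)C[C@H]2[C@@]12C=C[C@H](O[Si](C)(C)C(C)(C)C)[C@@](C)(C(=O)O1)[C@H]2[C@@H]3C(=O)OCC[Si](C)(C)C | intermediate
13 | 3-O-TBS 12ξ,15α-dihydroxy-GA3 2-(trimethylsilyl)ethyl ester | C=C1[C@H](O)[C@]23C[C@@]1(O)C(O)C[C@H]2[C@@]12C=C[C@H](O[Si](C)(C)C(C)(C)C)[C@@](C)(C(=O)O1)[C@H]2[C@@H]3C(=O)OCC[Si](C)(C)C | intermediate
14 | 3-O-TBS 12,15-dioxo-GA3 2-(trimethylsilyl)ethyl ester | C=C1C(=O)[C@]23C[C@@]1(O)C(=O)C[C@H]2[C@@]12C=C[C@H](O[Si](C)(C)C(C)(C)C)[C@@](C)(C(=O)O1)[C@H]2[C@@H]3C(=O)OCC[Si](C)(C)C | intermediate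
15 | 3-O-TBS GA32 2-(trimethylsilyl)ethyl ester (12α,15β) | C=C1[C@@H](O)[C@]23C[C@@]1(O)[C@@H](O)C[C@H]2[C@@]12C=C[C@H](O[Si](C)(C)C(C)(C)C)[C@@](C)(C(=O)O1)[C@H]2[C@@H]3C(=O)OCC[Si](C)(C)C | intermediate
16 | GA32 (12α,15β-dihydroxy-GA3) | C=C1[C@@H](O)[C@]23C[C@@]1(O)[C@@H](O)C[C@H]2[C@@]12C=C[C@H](O)[C@@](C)(C(=O)O1)[C@H]2[C@@H]3C(=O)O | target

## Step count and risks

Total step count: 11. Longest linear sequence: 11 (fully linear from 1).

The three steps most likely to fail:

Step 7. SmI2 may strip the 12-hydroxyl from the α-hydroxy ketone or give pinacol dimers instead of the ketyl–alkyne closure. The fallback sets out from 9 and closes ring D through a π-acid instead of a ketyl. Et3SiOTf/Et3N in CH2Cl2 silylates the 12-OH and enolises toward the oxygenated carbon to give the 12,13-bis(triethylsilyloxy) enediol ether F1. Ph3PAuNTf2 (5 mol %, monovalent gold) in CH2Cl2/MeOH then triggers a 5-exo-dig Conia-ene-type carbocyclisation from C13 onto the alkyne, giving the ring-D-closed 12-oxo 13-triethylsilyl ether F2. NaBH4 in MeOH gives the 12α-alcohol F3, and HF·pyridine in THF at 0 °C removes the tertiary triethylsilyl group. The fallback comes back to the route at 10, as its 12α-epimer.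

Step 6. The enolate hydroxylation may suffer from C12/C14 regiochemistry, competing deprotonation of the alkyne, or over-oxidation. The fallback sets out from 7 and uses an enamine-type [3,3]-sigmatropic rearrangement instead of an enolate. N-methyl-O-benzoylhydroxylamine hydrochloride in DMSO at rt condenses with the ketone toward the less hindered C12, and the N-vinyl-O-benzoyl hydroxylamine rearranges to the 12-benzoyloxy ketone F4. K2CO3 in MeOH at 0 °C removes the benzoate, and the fallback comes back to the route at 9.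

Step 10. The facial selectivity at C15 or C12 may be poor, and the 15α-alkoxide may lactonise onto the C7 ester.

## Further compounds

F1 | step 7 | 12,13-bis(triethylsilyloxy) enediol ether of 9 | C#CC[C@]23CC(O[Si](CC)(CC)CC)=C(O[Si](CC)(CC)CC)C[C@H]2[C@@]12C=C[C@H](O[Si](C)(C)C(C)(C)C)[C@@](C)(C(=O)O1)[C@H]2[C@@H]3C(=O)OCC[Si](C)(C)C
F2 | step 7 | ring-D-closed 12-oxo 13-O-triethylsilyl 3-O-TBS GA3 2-(trimethylsilyl)ethyl ester | C=C1C[C@]23C[C@@]1(O[Si](CC)(CC)CC)C(=O)C[C@H]2[C@@]12C=C[C@H](O[Si](C)(C)C(C)(C)C)[C@@](C)(C(=O)O1)[C@H]2[C@@H]3C(=O)OCC[Si](C)(C)C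
F3 | step 7 | 12α-hydroxy 13-O-triethylsilyl 3-O-TBS GA3 2-(trimethylsilyl)ethyl ester | C=C1C[C@]23C[C@@]1(O[Si](CC)(CC)CC)[C@@H](O)C[C@H]2[C@@]12C=C[C@H](O[Si](C)(C)C(C)(C)C)[C@@](C)(C(=O)O1)[C@H]2[C@@H]3C(=O)OCC[Si](C)(C)C
F4 | step 6 | 12-benzoyloxy-13-ketone derived from 7 (C12 epimers) | C#CC[C@]23CC(=O)C(OC(=O)c4ccccc4)C[C@H]2[C@@]12C=C[C@H](O[Si](C)(C)C(C)(C)C)[C@@](C)(C(=O)O1)[C@H]2[C@@H]3C(=O)OCC[Si](C)(C)C
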